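**Retrosynthetic overview**

1. The target is numbered as a 3a,6a-dihydropentalene-1,6-dione: C1=O, C2H=C3(styryl), C3a–H, C4(3,5-dihydroxyphenyl)=C5(3,4,5-trihydroxyphenyl), C6=O, C6a–OH. The enabling feature is the ring-fusion carbinol C6a between the two ring carbonyls C1 and C6 (a 2-hydroxy-1,3-diketone). This is the retron of an α-ketol 1,2-acyl shift: returning C1 from C6a to C6 opens cyclopentenone ring A (C1–C2–C3–C3a–C6a) to a six-membered ring C1–C2–C3–C3a–C6a–C6 with three contiguous oxygenated carbons (C1, C6, C6a), i.e. an oxidised pyrogallol ring.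
2. That six-membered ring, bridged from C6 over C5=C4 to C3a, is a 1-hydroxybicyclo[3.2.1]octa-3,6-diene-2,8-dione. It is the (5+2) adduct of a 3-hydroxy-o-quinone and the diarylalkyne C4≡C5, which copies the presumed biogenetic union of an oxidised 3,4,5-trihydroxyphenyl ring with the two-carbon unit of a second stilbene.
3. Disconnections: seven O–CH3 bonds (last step); C3–styryl by Suzuki–Miyaura coupling of a C3 bromide (bromine stands in for the styryl group during the key step so that the quinone cation cannot spread into a side chain); C3a–C4 and C6–C5 by (5+2) cycloaddition; C1–C6a by acyl shift; the alkyne by Sonogashira coupling.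
4. Ring order: the flat ring of 5-bromopyrogallol is dearomatised to the bridged adduct, which already contains ring B (C3a–C4–C5–C6–C6a); its six-membered ring then contracts to ring A. Both stereocentres arise in this one operation under a chiral Brønsted acid.

Key step: step 4

Assumption: the sense of induction of the chiral acid in step 4 cannot be derived from precedent; the catalyst is used as whichever antipode is found to give the (3aS,6aS) series.

**Route**

Step 1
Reactants: 1 1-ethynyl-3,5-dimethoxybenzene; 2 5-iodo-1,2,3-trimethoxybenzene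
Product: 3 5-[(3,5-dimethoxyphenyl)ethynyl]-1,2,3-trimethoxybenzene
Conditions: PdCl2(PPh3)2 (2 mol%), CuI (4 mol%), Et3N, THF, rt → 50 °C
Reagents that add atoms: none
Why: Sonogashira coupling; Pd(0) inserts into the aryl iodide and the copper acetylide of 1 transmetalates, which should give the unsymmetrical diarylalkyne without touching the methyl ethers.

Step 2
Reactants: 1 1-ethynyl-3,5-dimethoxybenzene
Product: 4 2-[(E)-2-(3,5-dimethoxyphenyl)ethenyl]-4,4,5,5-tetramethyl-1,3,2-dioxaborolane
Conditions: HBpin (1.1 equiv), Cp2Zr(H)Cl (5 mol%), Et3N (10 mol%), neat, 60 °C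
Reagents that add atoms: pinacolborane, [H]B1OC(C)(C)C(C)(C)O1
Why: Zirconocene-hydride-catalysed hydroboration of a terminal alkyne is a syn addition with boron at the terminal carbon, which sets the E geometry of the vinyl boronate.

Step 3
Reactants: 5 5-bromo-1,2,3-trimethoxybenzene
Product: 6 5-bromobenzene-1,2,3-triol
Conditions: BBr3 (4 equiv), CH2Cl2, −78 °C → rt; H2O; work-up and storage under Ar
Reagents that add atoms: none
Why: BBr3 demethylation of aryl methyl ethers (O-coordination, bromide attack at methyl); the aryl bromide is inert and the air-sensitive pyrogallol is kept under argon.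

Step 4
Reactants: 6 5-bromobenzene-1,2,3-triol; 3 5-[(3,5-dimethoxyphenyl)ethynyl]-1,2,3-trimethoxybenzene
Product: 9 (3aS,6aS)-3-bromo-4-(3,5-dimethoxyphenyl)-6a-hydroxy-5-(3,4,5-trimethoxyphenyl)-3a,6a-dihydropentalene-1,6-dione, via hydroxy-o-quinone 7 (not isolated), via bridged dienedione 8 (not isolated)
Conditions: (i) Ag2O (2 equiv), MgSO4, Et2O, −20 °C, cold filtration under Ar; (ii) 3 (1.5 equiv), enantiopure 3,3′-bis(2,4,6-triisopropylphenyl)-1,1′-binaphthyl-2,2′-diyl N-triflylphosphoramide (10 mol%), 4 Å MS, CH2Cl2, −78 → −30 °C; (iii) i-Pr2NEt (1.2 equiv), −30 → 0 °C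
Reagents that add atoms: none
Why: Proposed new method: Ag2O dehydrogenates 6 to the flat hydroxy-o-quinone 7 (numbered C1=O, C2=O, C3–OH, C4–H, C5–Br, C6–H); the chiral N-triflylphosphoramide binds the enol O–H and the central C2=O, which turns C2–C3(OH)–C4 into a 2-hydroxyallyl cation, the alkyne carbon bearing the 3,5-dimethoxyphenyl ring attacks C4 (the vinyl cation is then stabilised by the 4-methoxy group of the trimethoxyphenyl ring) and the enediol carbon C2 captures that cation, a stepwise cationic (5+2) cycloaddition that closes the seven-membered ring and, by formally 5-endo-dig C-attack of the enol on the vinyl cation, the five-membered ring B of 8. On addition of i-Pr2NEt the bridgehead alkoxide of 8, which sits between the enone carbonyl C2 and the strained bridging carbonyl C8, should undergo an α-ketol (acyloin) rearrangement in which acyl carbon C2 migrates from C1 to C8, so that the six-membered ring C1–C2–C3–C4–C5–C8 contracts to cyclopentenone ring A of 9, driven by loss of the 7-norbornenone-type strain and by conjugation of the new C6 ketone with the diaryl alkene. Closest known reaction types are the acid-promoted (5+2) cycloadditions of alkoxyquinones and quinone monoketals with aryl alkenes (also run with chiral titanium TADDOLates), the perezone–pipitzol and purpurogallin-type (5+2) reactions of hydroxyquinones, chiral phosphoramide ion-pair catalysis of oxygenated pentadienyl cations (Nazarov cyclisation) and the humulone-to-isohumulone acyloin ring contraction; new are the alkyne as two-carbon partner, the catalytic enantioselective use of a hydroxy-o-quinone and the merger with the acyl shift. The stereocentre C5 of 8 (C3a of 9) is set by the catalyst, which shields one of the two enantiotopic faces of the bound quinone in the first C–C bond formation; C1 of 8 follows from the bridged ring, and the suprafacial acyl shift relays this to C6a of 9, where only the cis ring fusion is possible. The step needs the stated aryl regiochemistry, C- rather than O-capture of the vinyl cation (O-capture would aromatise to a 2,3-diarylbenzofuran) and survival of 8 against cheletropic loss of CO to a tropolone; these are to be secured by the electronic bias of the two aryl rings, by low temperature with the immediate irreversible acyl shift, and by the bromine at C5 of 7, which replaces the styryl group so that the cation cannot spread into a side chain.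

Step 5
Reactants: 9 (3aS,6aS)-3-bromo-4-(3,5-dimethoxyphenyl)-6a-hydroxy-5-(3,4,5-trimethoxyphenyl)-3a,6a-dihydropentalene-1,6-dione; 4 2-[(E)-2-(3,5-dimethoxyphenyl)ethenyl]-4,4,5,5-tetramethyl-1,3,2-dioxaborolane
Product: 10 (3aS,6aS)-4-(3,5-dimethoxyphenyl)-3-[(E)-2-(3,5-dimethoxyphenyl)ethenyl]-6a-hydroxy-5-(3,4,5-trimethoxyphenyl)-3a,6a-dihydropentalene-1,6-dione
Conditions: Pd(dppf)Cl2·CH2Cl2 (5 mol%), K3PO4 (2 equiv), THF–H2O (10:1), degassed, rt → 40 °C
Reagents that add atoms: none
Why: Suzuki–Miyaura coupling; the β-bromo enone undergoes fast oxidative addition and the E vinyl boronate transfers its alkenyl group with retention of geometry, while the mild phosphate base near room temperature should leave the 2-hydroxy-1,3-diketone and both stereocentres untouched.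

Step 6
Reactants: 10 (3aS,6aS)-4-(3,5-dimethoxyphenyl)-3-[(E)-2-(3,5-dimethoxyphenyl)ethenyl]-6a-hydroxy-5-(3,4,5-trimethoxyphenyl)-3a,6a-dihydropentalene-1,6-dione
Product: 11 (3aS,6aS)-4-(3,5-dihydroxyphenyl)-3-[(E)-2-(3,5-dihydroxyphenyl)ethenyl]-6a-hydroxy-5-(3,4,5-trihydroxyphenyl)-3a,6a-dihydropentalene-1,6-dione
Conditions: BBr3 (15 equiv), CH2Cl2, −78 → 0 °C; then MeOH, H2O
Reagents that add atoms: none
Why: Exhaustive BBr3 cleavage of the seven aryl methyl ethers; the tertiary alcohol should not ionise because its cation would lie between two carbonyl groups, and the ring-fusion centres cannot epimerise because only the cis-fused bicycle exists.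

**Compound list**

1 | 1-ethynyl-3,5-dimethoxybenzene | COc1cc(OC)cc(C#C)c1 | starting material
2 | 5-iodo-1,2,3-trimethoxybenzene | COc1cc(I)cc(OC)c1OC | starting material
3 | 5-[(3,5-dimethoxyphenyl)ethynyl]-1,2,3-trimethoxybenzene | COc1cc(OC)cc(C#Cc2cc(OC)c(OC)c(OC)c2)c1 | intermediate
4 | 2-[(E)-2-(3,5-dimethoxyphenyl)ethenyl]-4,4,5,5-tetramethyl-1,3,2-dioxaborolane | COc1cc(OC)cc(/C=C/B2OC(C)(C)C(C)(C)O2)c1 | intermediate
5 | 5-bromo-1,2,3-trimethoxybenzene | COc1cc(Br)cc(OC)c1OC | starting material
6 | 5-bromobenzene-1,2,3-triol | Oc1cc(Br)cc(O)c1O | intermediate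
7 | 5-bromo-3-hydroxycyclohexa-3,5-diene-1,2-dione (not isolated) | O=C1C(=O)C(O)=CC(Br)=C1 | intermediate
8 | (1R,5S)-4-bromo-6-(3,5-dimethoxyphenyl)-1-hydroxy-7-(3,4,5-trimethoxyphenyl)bicyclo[3.2.1]octa-3,6-diene-2,8-dione (not isolated) | O[C@]12C(=O)C=C(Br)[C@H](C1=O)C(c1cc(OC)cc(OC)c1)=C2c1cc(OC)c(OC)c(OC)c1 | intermediate
9 | (3aS,6aS)-3-bromo-4-(3,5-dimethoxyphenyl)-6a-hydroxy-5-(3,4,5-trimethoxyphenyl)-3a,6a-dihydropentalene-1,6-dione | O=C1C=C(Br)[C@H]2C(c3cc(OC)cc(OC)c3)=C(c3cc(OC)c(OC)c(OC)c3)C(=O)[C@@]12O | intermediate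
10 | (3aS,6aS)-4-(3,5-dimethoxyphenyl)-3-[(E)-2-(3,5-dimethoxyphenyl)ethenyl]-6a-hydroxy-5-(3,4,5-trimethoxyphenyl)-3a,6a-dihydropentalene-1,6-dione | O=C1C=C(/C=C/c2cc(OC)cc(OC)c2)[C@H]2C(c3cc(OC)cc(OC)c3)=C(c3cc(OC)c(OC)c(OC)c3)C(=O)[C@@]12O | intermediate
11 | (3aS,6aS)-4-(3,5-dihydroxyphenyl)-3-[(E)-2-(3,5-dihydroxyphenyl)ethenyl]-6a-hydroxy-5-(3,4,5-trihydroxyphenyl)-3a,6a-dihydropentalene-1,6-dione | O=C1C=C(/C=C/c2cc(O)cc(O)c2)[C@H]2C(c3cc(O)cc(O)c3)=C(c3cc(O)c(O)c(O)c3)C(=O)[C@@]12O | target

**Step count and risks**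

Total step count: 6. Longest linear sequence: 4 steps (5 → 6 → 9 → 10 → 11; the sequence 1 → 3 → 9 → 10 → 11 is equally long).

Steps most likely to fail:

1. Step 4 (proposed new method). The hydrogen-bonded quinone may not be electrophilic enough for the diarylalkyne; the vinyl cation may be captured at oxygen with aromatisation instead of at carbon; the bridged dienedione may lose carbon monoxide before the acyl shift; or face discrimination by the catalyst may be poor. Fallback with known chemistry, setting out from 6 and coming back at 9: the alkyne is replaced by the proven two-carbon partner of acid-promoted quinone (5+2) cycloadditions, an electron-rich aryl alkene, and the missing unsaturation and the absolute configuration are supplied afterwards. Horner–Wadsworth–Emmons reaction of commercial diethyl (3,5-dimethoxybenzyl)phosphonate with commercial 3,4,5-trimethoxybenzaldehyde (NaH, THF) gives (E)-1-(3,5-dimethoxyphenyl)-2-(3,4,5-trimethoxyphenyl)ethene F1. Quinone 7, generated from 6 with Ag2O as in step 4, is combined with F1 and an achiral acid (CF3CO2H or BF3·OEt2, CH2Cl2, −78 °C) to give the racemic bridged dione rac-4-bromo-6-(3,5-dimethoxyphenyl)-1-hydroxy-7-(3,4,5-trimethoxyphenyl)bicyclo[3.2.1]oct-3-ene-2,8-dione F2 (6,7-trans; either trans isomer serves). i-Pr2NEt in CH2Cl2 brings about the α-ketol ring contraction to the racemic 3a,4,5,6a-tetrahydropentalene-1,6-dione F3. DDQ in dioxane at 80 °C dehydrogenates the doubly benzylic C4–C5 bond next to the C6 ketone to racemic 9, and preparative HPLC on a chiral stationary phase separates 9 from its (3aR,6aR) enantiomer F4.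

2. Step 6. Lewis-acid-induced Friedel–Crafts cyclisation of an electron-rich aryl ring onto the boron-activated styryl dienone, addition of HBr to the dienone, or incomplete cleavage of seven ethers. Fallback, setting out from 9 and coming back at 11: the five methyl ethers are cleaved before the acid-sensitive side arm exists, and the arm is brought in as a bis-silyl ether. BBr3 (CH2Cl2, −78 → 0 °C) converts 9 into the pentaphenol (3aS,6aS)-3-bromo-4-(3,5-dihydroxyphenyl)-6a-hydroxy-5-(3,4,5-trihydroxyphenyl)-3a,6a-dihydropentalene-1,6-dione F5. Commercial 3,5-dihydroxybenzaldehyde is silylated (TBSCl, imidazole, DMF) to 3,5-bis(tert-butyldimethylsilyloxy)benzaldehyde F6, which with lithiated bis[(pinacolato)boryl]methane (LiTMP, THF, −78 °C → rt, boron-Wittig olefination) gives the E vinyl boronate F7. Suzuki–Miyaura coupling of F5 with F7 (Pd(dppf)Cl2, K3PO4, degassed THF–H2O, rt) gives the bis-silyl ether F8 of the target, and HF·pyridine (THF, 0 °C) releases 11.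

3. Step 5. Base-induced retro-Claisen opening or α-ketol equilibration of the 2-hydroxy-1,3-diketone, air oxidation of its dienolate, or protodeboronation of 4 before transmetalation. Fallback, setting out from 9 and 1 and coming back at 10: a base-free Stille coupling. Radical hydrostannation of 1 (Bu3SnH, AIBN, toluene, 80 °C, E isomer by equilibration) gives (E)-tributyl[2-(3,5-dimethoxyphenyl)ethenyl]stannane F9, which couples with 9 under neutral conditions (Pd2(dba)3, AsPh3, CuI, DMF, rt) to give 10.

**Further compounds**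

F1 | step 4 | (E)-1-(3,5-dimethoxyphenyl)-2-(3,4,5-trimethoxyphenyl)ethene | COc1cc(OC)cc(/C=C/c2cc(OC)c(OC)c(OC)c2)c1
F2 | step 4 | rac-4-bromo-6-(3,5-dimethoxyphenyl)-1-hydroxy-7-(3,4,5-trimethoxyphenyl)bicyclo[3.2.1]oct-3-ene-2,8-dione, 6,7-trans, C7 aryl on the side of the C8 bridge (one enantiomer drawn) | O[C@]12C(=O)C=C(Br)[C@H](C1=O)[C@@H](c1cc(OC)cc(OC)c1)[C@@H]2c1cc(OC)c(OC)c(OC)c1
F3 | step 4 | rac-3-bromo-4-(3,5-dimethoxyphenyl)-6a-hydroxy-5-(3,4,5-trimethoxyphenyl)-3a,4,5,6a-tetrahydropentalene-1,6-dione, cis-fused, 4,5-trans (one enantiomer drawn) | O=C1C=C(Br)[C@H]2[C@@H](c3cc(OC)cc(OC)c3)[C@H](c3cc(OC)c(OC)c(OC)c3)C(=O)[C@@]12O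
F4 | step 4 | (3aR,6aR)-3-bromo-4-(3,5-dimethoxyphenyl)-6a-hydroxy-5-(3,4,5-trimethoxyphenyl)-3a,6a-dihydropentalene-1,6-dione | O=C1C=C(Br)[C@@H]2C(c3cc(OC)cc(OC)c3)=C(c3cc(OC)c(OC)c(OC)c3)C(=O)[C@]12O
F5 | step 6 | (3aS,6aS)-3-bromo-4-(3,5-dihydroxyphenyl)-6a-hydroxy-5-(3,4,5-trihydroxyphenyl)-3a,6a-dihydropentalene-1,6-dione | O=C1C=C(Br)[C@H]2C(c3cc(O)cc(O)c3)=C(c3cc(O)c(O)c(O)c3)C(=O)[C@@]12O
F6 | step 6 | 3,5-bis(tert-butyldimethylsilyloxy)benzaldehyde | O=Cc1cc(O[Si](C)(C)C(C)(C)C)cc(O[Si](C)(C)C(C)(C)C)c1
F7 | step 6 | 2-{(E)-2-[3,5-bis(tert-butyldimethylsilyloxy)phenyl]ethenyl}-4,4,5,5-tetramethyl-1,3,2-dioxaborolane | CC(C)(C)[Si](C)(C)Oc1cc(O[Si](C)(C)C(C)(C)C)cc(/C=C/B2OC(C)(C)C(C)(C)O2)c1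
F8 | step 6 | (3aS,6aS)-3-{(E)-2-[3,5-bis(tert-butyldimethylsilyloxy)phenyl]ethenyl}-4-(3,5-dihydroxyphenyl)-6a-hydroxy-5-(3,4,5-trihydroxyphenyl)-3a,6a-dihydropentalene-1,6-dione | O=C1C=C(/C=C/c2cc(O[Si](C)(C)C(C)(C)C)cc(O[Si](C)(C)C(C)(C)C)c2)[C@H]2C(c3cc(O)cc(O)c3)=C(c3cc(O)c(O)c(O)c3)C(=O)[C@@]12O
F9 | step 5 | (E)-tributyl[2-(3,5-dimethoxyphenyl)ethenyl]stannane | CCCC[Sn](CCCC)(CCCC)/C=C/c1cc(OC)cc(OC)c1
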